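**Retrosynthetic overview**

1. Labels: the upper flavan U has benzo ring A, pyran ring C and aryl ring B; the lower epiafzelechin unit L has benzo ring D, pyran ring F and aryl ring E. The target is reached last by methanolysis of an L-C3 acetate and hydrogenolysis of five benzyl ethers.
2. The plan rests on ring F: a pyran fused to ring D whose bonds L-O1–L-C2 and L-C3–L-C4 lie on either side of the cis L-C2/L-C3 pair. Cutting both bonds leaves a ring D ortho-quinone methide (L-O1, L-C8a, L-C4a, L-C4) and a (Z)-2-arylvinyl acetate, whose cis geometry maps onto the 2,3-cis pattern.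
3. The quinone methide comes from a ring D salicyl alcohol that already carries U-C4 on L-C8, so the 4→8 link is settled before ring F exists. The salicyl alcohol is made from the phenol by ortho-formylation and reduction.
4. U-C4–L-C8 is formed by Friedel–Crafts capture of a flavan-4-yl cation by 3,5-bis(benzyloxy)phenol, trans to the U-C2 aryl group. U-C2 is set by enantioselective conjugate addition of an arylboronic acid to 7-benzyloxychromone.
5. Ring order: rings A and C are bought as the chromone, ring B is added, ring D is attached, and ring F is closed last, bringing ring E with it.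

Key step: step 8

Assumption: the (R)-pyridine-oxazoline ligand in step 2 is taken to give the (2S)-flavanone, by analogy with the facial preference of this catalyst family on cyclic enones; if the opposite sense is found, the (S)-ligand is used and nothing else changes.

Remark: the C4 configuration of alcohol 5 is lost on ionisation in step 4, so any 2,4-trans epimer from step 3 is carried forward.

**Step 1**
Reactants: 1 7-hydroxychromone
Product: 2 7-(benzyloxy)-4H-chromen-4-one
Conditions: BnBr, K2CO3, acetone, reflux
Reagents that add atoms: benzyl bromide, BrCc1ccccc1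
Why: Williamson ether synthesis on the acidic 7-hydroxyl under mild carbonate conditions that leave the chromone ring intact; no stereocenter is formed.

**Step 2**
Reactants: 2 7-(benzyloxy)-4H-chromen-4-one; 3 4-(benzyloxy)phenylboronic acid
Product: 4 (2S)-7-(benzyloxy)-2-[4-(benzyloxy)phenyl]chroman-4-one
Conditions: Pd(OCOCF3)2 (5 mol%), (R)-4-tert-butyl-2-(pyridin-2-yl)-4,5-dihydrooxazole (6 mol%), NH4PF6 (30 mol%), H2O (5 equiv), 3 (2 equiv), ClCH2CH2Cl, 60 °C
Reagents that add atoms: none
Why: Palladium-catalysed asymmetric conjugate addition of an arylboronic acid to a chromone: transmetalation to the cationic divalent palladium–pyridine-oxazoline complex, enantioface-selective insertion of the C2=C3 bond under ligand control (sets U-C2 as S) and protonolysis of the palladium enolate by water.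

**Step 3**
Reactants: 4 (2S)-7-(benzyloxy)-2-[4-(benzyloxy)phenyl]chroman-4-one
Product: 5 (2S,4S)-7-(benzyloxy)-2-[4-(benzyloxy)phenyl]chroman-4-ol
Conditions: NaBH4, MeOH/THF, 0 °C
Reagents that add atoms: none
Why: Borohydride reduction of the aryl ketone, with hydride expected to attack axially to give mainly the 2,4-cis alcohol; the cold, weakly basic medium should not open the flavanone ring, so U-C2 is kept.

**Step 4**
Reactants: 5 (2S,4S)-7-(benzyloxy)-2-[4-(benzyloxy)phenyl]chroman-4-ol; 6 3,5-bis(benzyloxy)phenol
Product: 8 2-[(2S,4R)-7-(benzyloxy)-2-[4-(benzyloxy)phenyl]chroman-4-yl]-3,5-bis(benzyloxy)phenol, via flavan-4-yl cation 7 (not isolated)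
Conditions: 6 (3 equiv), TMSOTf (0.2 equiv), CH2Cl2, −40 °C; Et3N quench
Reagents that add atoms: none
Why: Friedel–Crafts alkylation through SN1 ionisation of the benzylic alcohol to cation 7 (stabilised by the para 7-benzyloxy group and the ortho ring oxygen), which the phenol should capture at the carbon ortho to its free hydroxyl, the carbon between the two benzyloxy groups being shielded in the same way as C6 of 5,7-di-O-benzyl flavan-3-ol nucleophiles, and from the face trans to the equatorial U-C2 aryl group by pseudo-axial attack on the half-chair cation, which sets U-C4 as R.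

**Step 5**
Reactants: 8 2-[(2S,4R)-7-(benzyloxy)-2-[4-(benzyloxy)phenyl]chroman-4-yl]-3,5-bis(benzyloxy)phenol
Product: 9 3-[(2S,4R)-7-(benzyloxy)-2-[4-(benzyloxy)phenyl]chroman-4-yl]-4,6-bis(benzyloxy)-2-hydroxybenzaldehyde
Conditions: MgCl2, Et3N, (CH2O)n, THF, reflux
Reagents that add atoms: paraformaldehyde (as formaldehyde), C=O
Why: Casnati–Skattebøl ortho-formylation, in which the magnesium phenoxide delivers formaldehyde only to the one free ortho carbon (the future L-C4a) and a second formaldehyde oxidises the hydroxymethyl stage by hydride transfer; the carbon para to the hydroxyl is not touched and no stereocenter is affected.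

**Step 6**
Reactants: 9 3-[(2S,4R)-7-(benzyloxy)-2-[4-(benzyloxy)phenyl]chroman-4-yl]-4,6-bis(benzyloxy)-2-hydroxybenzaldehyde
Product: 10 2-[(2S,4R)-7-(benzyloxy)-2-[4-(benzyloxy)phenyl]chroman-4-yl]-3,5-bis(benzyloxy)-6-(hydroxymethyl)phenol
Conditions: NaBH4 (1 equiv), THF/MeOH, 0 °C; pH 7 buffer work-up, used crude
Reagents that add atoms: none
Why: Borohydride reduction of the salicylaldehyde to the salicyl alcohol, kept cold, brief and neutral on work-up because this electron-rich benzylic alcohol ionises easily.

**Step 7**
Reactants: 11 1-(benzyloxy)-4-ethynylbenzene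
Product: 12 (Z)-2-[4-(benzyloxy)phenyl]ethenyl acetate
Conditions: AcOH (1.2 equiv), Ru(η3-2-methylallyl)2(dppb) (2 mol%), toluene, 50 °C
Reagents that add atoms: acetic acid, CC(=O)O
Why: Ruthenium-catalysed anti-Markovnikov addition of a carboxylic acid to a terminal alkyne through a ruthenium vinylidene, in which acetate adds to the metal-bound carbon and protonolysis releases the (Z)-enol ester.

**Step 8**
Reactants: 10 2-[(2S,4R)-7-(benzyloxy)-2-[4-(benzyloxy)phenyl]chroman-4-yl]-3,5-bis(benzyloxy)-6-(hydroxymethyl)phenol; 12 (Z)-2-[4-(benzyloxy)phenyl]ethenyl acetate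
Product: 14 (2R,3R)-5,7-bis(benzyloxy)-2-[4-(benzyloxy)phenyl]-8-[(2S,4R)-7-(benzyloxy)-2-[4-(benzyloxy)phenyl]chroman-4-yl]chroman-3-yl acetate, via ortho-quinone methide 13 (not isolated)
Conditions: 12 (3 equiv), TRIP [3,3'-bis(2,4,6-triisopropylphenyl)-1,1'-binaphthalene-2,2'-diyl hydrogen phosphate] (10 mol%) of the handedness that delivers (2R,3R)-14, 4 Å molecular sieves, toluene, −20 °C → rt
Reagents that add atoms: none
Why: Proposed new method: the phosphoric acid protonates the benzylic hydroxyl of 10, water leaves, and ortho-quinone methide 13 stays hydrogen-bonded to the chiral phosphate at its oxygen; its electrophilic methylene (L-C4) then bonds to the acetoxy-bearing carbon of 12 while positive charge builds on the carbon stabilised by the para-benzyloxyphenyl group, and the quinone methide oxygen closes onto that carbon in the same asynchronous, suprafacial event. The closest known reaction type is the stereospecific inverse-electron-demand oxa-Diels–Alder reaction of ortho-quinone methides with beta-substituted styrenes, together with chiral phosphoric acid control of ortho-quinone methide cycloadditions with alkenes that carry a hydrogen-bond donor; a (Z)-enol ester as the two-carbon partner and facial control without a donor group have not been shown. Ring F is closed by intermolecular hetero-[4+2] cycloaddition, the four-atom unit L-O1/L-C8a/L-C4a/L-C4 of ring D joining the two alkene carbons through the new bonds L-O1–L-C2 and L-C3–L-C4. L-C2 and L-C3 are set together: their cis relationship should follow from retention of the (Z)-alkene geometry, and their absolute sense (2R,3R) has to come from the phosphate shielding one face of the bound quinone methide next to the U-C4 stereocentre, so which catalyst antipode is matched must be settled by running both. The step needs regioselectivity, which the para-alkoxystyrene polarisation of 12 and the single free ortho oxygen of ring D should secure (L-C5–O is benzylated and U-C4 already sits on L-C8), and it needs cis fidelity, which holds only if ring closure outruns bond rotation in the benzylic cation-like stage.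

**Step 9**
Reactants: 14 (2R,3R)-5,7-bis(benzyloxy)-2-[4-(benzyloxy)phenyl]-8-[(2S,4R)-7-(benzyloxy)-2-[4-(benzyloxy)phenyl]chroman-4-yl]chroman-3-yl acetate
Product: 15 (2R,3R)-5,7-bis(benzyloxy)-2-[4-(benzyloxy)phenyl]-8-[(2S,4R)-7-(benzyloxy)-2-[4-(benzyloxy)phenyl]chroman-4-yl]chroman-3-ol
Conditions: K2CO3 (0.2 equiv), MeOH/THF, rt
Reagents that add atoms: none
Why: Base-catalysed transesterification of the secondary acetate with methanol; with every phenol benzylated there is no quinone methide pathway for epimerisation at L-C2.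

**Step 10**
Reactants: 15 (2R,3R)-5,7-bis(benzyloxy)-2-[4-(benzyloxy)phenyl]-8-[(2S,4R)-7-(benzyloxy)-2-[4-(benzyloxy)phenyl]chroman-4-yl]chroman-3-ol
Product: 16 (2R,3R)-2-(4-hydroxyphenyl)-8-[(2S,4R)-7-hydroxy-2-(4-hydroxyphenyl)chroman-4-yl]chromane-3,5,7-triol
Conditions: H2 (1 atm), Pd(OH)2/C, THF/MeOH, rt
Reagents that add atoms: none
Why: Catalytic hydrogenolysis of the five aryl benzyl ethers under neutral conditions, which should leave the cyclic benzylic C–O bonds, the U-C4–L-C8 bond and all four stereocenters untouched.

**Compound list**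

1 | 7-hydroxy-4H-chromen-4-one (7-hydroxychromone) | O=c1ccoc2cc(O)ccc12 | starting material
2 | 7-(benzyloxy)-4H-chromen-4-one | O=c1ccoc2cc(OCc3ccccc3)ccc12 | intermediate
3 | 4-(benzyloxy)phenylboronic acid | OB(O)c1ccc(OCc2ccccc2)cc1 | starting material
4 | (2S)-7-(benzyloxy)-2-[4-(benzyloxy)phenyl]chroman-4-one | O=C1C[C@@H](c2ccc(OCc3ccccc3)cc2)Oc2cc(OCc3ccccc3)ccc12 | intermediate
5 | (2S,4S)-7-(benzyloxy)-2-[4-(benzyloxy)phenyl]chroman-4-ol | O[C@H]1C[C@@H](c2ccc(OCc3ccccc3)cc2)Oc2cc(OCc3ccccc3)ccc12 | intermediate
6 | 3,5-bis(benzyloxy)phenol | Oc1cc(OCc2ccccc2)cc(OCc2ccccc2)c1 | starting material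
7 | (2S)-7-(benzyloxy)-2-[4-(benzyloxy)phenyl]chroman-4-ylium (flavan-4-yl cation) | [CH+]1C[C@@H](c2ccc(OCc3ccccc3)cc2)Oc2cc(OCc3ccccc3)ccc12 | intermediate (not isolated)
8 | 2-[(2S,4R)-7-(benzyloxy)-2-[4-(benzyloxy)phenyl]chroman-4-yl]-3,5-bis(benzyloxy)phenol | c1ccccc1COc1ccc([C@@H]2C[C@@H](c3c(OCc5ccccc5)cc(OCc5ccccc5)cc3O)c3ccc(OCc5ccccc5)cc3O2)cc1 | intermediate
9 | 3-[(2S,4R)-7-(benzyloxy)-2-[4-(benzyloxy)phenyl]chroman-4-yl]-4,6-bis(benzyloxy)-2-hydroxybenzaldehyde | c1ccccc1COc1ccc([C@@H]2C[C@@H](c3c(OCc5ccccc5)cc(OCc5ccccc5)c(C=O)c3O)c3ccc(OCc5ccccc5)cc3O2)cc1 | intermediate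
10 | 2-[(2S,4R)-7-(benzyloxy)-2-[4-(benzyloxy)phenyl]chroman-4-yl]-3,5-bis(benzyloxy)-6-(hydroxymethyl)phenol | c1ccccc1COc1ccc([C@@H]2C[C@@H](c3c(OCc5ccccc5)cc(OCc5ccccc5)c(CO)c3O)c3ccc(OCc5ccccc5)cc3O2)cc1 | intermediate
11 | 1-(benzyloxy)-4-ethynylbenzene | C#Cc1ccc(OCc2ccccc2)cc1 | starting material
12 | (Z)-2-[4-(benzyloxy)phenyl]ethenyl acetate | CC(=O)O/C=C\c1ccc(OCc2ccccc2)cc1 | intermediate
13 | 2-[(2S,4R)-7-(benzyloxy)-2-[4-(benzyloxy)phenyl]chroman-4-yl]-3,5-bis(benzyloxy)-6-methylidenecyclohexa-2,4-dien-1-one (ortho-quinone methide) | C=C1C(OCc2ccccc2)=CC(OCc2ccccc2)=C([C@@H]2C[C@@H](c3ccc(OCc4ccccc4)cc3)Oc3cc(OCc4ccccc4)ccc32)C1=O | intermediate (not isolated)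
14 | (2R,3R)-5,7-bis(benzyloxy)-2-[4-(benzyloxy)phenyl]-8-[(2S,4R)-7-(benzyloxy)-2-[4-(benzyloxy)phenyl]chroman-4-yl]chroman-3-yl acetate | c1ccccc1COc1ccc([C@@H]2C[C@@H](c3c(OCc5ccccc5)cc(OCc5ccccc5)c4c3O[C@H](c3ccc(OCc5ccccc5)cc3)[C@H](OC(C)=O)C4)c3ccc(OCc5ccccc5)cc3O2)cc1 | intermediate
15 | (2R,3R)-5,7-bis(benzyloxy)-2-[4-(benzyloxy)phenyl]-8-[(2S,4R)-7-(benzyloxy)-2-[4-(benzyloxy)phenyl]chroman-4-yl]chroman-3-ol | c1ccccc1COc1ccc([C@@H]2C[C@@H](c3c(OCc5ccccc5)cc(OCc5ccccc5)c4c3O[C@H](c3ccc(OCc5ccccc5)cc3)[C@H](O)C4)c3ccc(OCc5ccccc5)cc3O2)cc1 | intermediate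
16 | (2R,3R)-2-(4-hydroxyphenyl)-8-[(2S,4R)-7-hydroxy-2-(4-hydroxyphenyl)chroman-4-yl]chromane-3,5,7-triol | Oc1ccc([C@@H]2C[C@@H](c3c(O)cc(O)c4c3O[C@H](c3ccc(O)cc3)[C@H](O)C4)c3ccc(O)cc3O2)cc1 | target

**Step count**

Total: 10 steps. Longest linear sequence: 9 steps (steps 1–6, then 8–10, from 7-hydroxychromone); step 7 is a one-step branch.

**Steps most likely to fail**

1. Step 8 (proposed new method). The addition may run stepwise through a long-lived para-benzyloxybenzyl cation, so that bond rotation before ring closure erodes the cis relationship. Facial selectivity may be poor because the enol ester offers the phosphate no hydrogen-bond donor and the bulky U unit sits next to the binding site. The released water may hydrolyse the enol acetate, or the quinone methide may oligomerise. Fallback with known chemistry, setting out from 5 and coming back at 15: purchased (−)-epiafzelechin F1 is benzylated on its three phenols (BnBr, K2CO3, DMF, rt; the secondary 3-hydroxyl stays free) to 5,7,4'-tri-O-benzyl-(−)-epiafzelechin F2. Alcohol 5 is then ionised with TMSOTf in CH2Cl2 at low temperature in the presence of excess F2. Cation 7 should be captured by L-C8 of F2, the position between the ring oxygen and the 7-benzyloxy group, trans to the U-C2 aryl group, as in acid-mediated 4→8 couplings of benzylated flavan-3-ols. This gives 15 directly and the route continues with step 10.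

2. Step 4. The cation may attack the carbon between the two benzyloxy groups or the phenol oxygen, the product may be alkylated a second time, and the trans to cis preference at U-C4 may be modest. Fallback setting out from 5 and coming back at 9: the nucleophile is changed to purchased 2,4,6-trihydroxybenzaldehyde F3, whose two free ring carbons are equivalent, so only one C-alkylation product is possible. Acid-mediated coupling with 5 (BF3·OEt2, dioxane) should give 3-[(2S,4R)-7-(benzyloxy)-2-[4-(benzyloxy)phenyl]chroman-4-yl]-2,4,6-trihydroxybenzaldehyde F4. Benzylation with about two equivalents of BnBr and K2CO3 in acetone should then etherify the 4- and 6-hydroxyls and leave the 2-hydroxyl, which is hydrogen-bonded to the aldehyde and flanked by the flavanyl group. This gives 9 and makes step 5 unnecessary.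

3. Step 2. The electron-rich boronic acid may protodeboronate, the electron-rich chromone may insert slowly, and the enantioselectivity may be insufficient or of the opposite sense. Fallback setting out from 2 and 3 and coming back at 5: the conjugate addition is run without asymmetric induction (Pd(OCOCF3)2, 2,2'-bipyridine, same solvent) to give racemic 7-(benzyloxy)-2-[4-(benzyloxy)phenyl]chroman-4-one F5. This is resolved kinetically by Noyori transfer hydrogenation with RuCl(p-cymene)[(S,S)-TsDPEN] in HCO2H/Et3N. The (2S)-ketone should be reduced faster, giving the (2S,4S)-cis alcohol 5, and the unreacted (R)-ketone is removed by chromatography; steps 2 and 3 are replaced.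

**Further compounds**

F1 | step 8 | (−)-epiafzelechin (purchased) | O[C@@H]1Cc2c(O)cc(O)cc2O[C@@H]1c1ccc(O)cc1
F2 | step 8 | 5,7,4'-tri-O-benzyl-(−)-epiafzelechin | O[C@@H]1Cc2c(OCc3ccccc3)cc(OCc3ccccc3)cc2O[C@@H]1c1ccc(OCc2ccccc2)cc1
F3 | step 4 | 2,4,6-trihydroxybenzaldehyde (purchased) | O=Cc1c(O)cc(O)cc1O
F4 | step 4 | 3-[(2S,4R)-7-(benzyloxy)-2-[4-(benzyloxy)phenyl]chroman-4-yl]-2,4,6-trihydroxybenzaldehyde | O=Cc1c(O)cc(O)c([C@@H]2C[C@@H](c3ccc(OCc4ccccc4)cc3)Oc3cc(OCc4ccccc4)ccc32)c1O
F5 | step 2 | racemic 7-(benzyloxy)-2-[4-(benzyloxy)phenyl]chroman-4-one | O=C1CC(c2ccc(OCc3ccccc3)cc2)Oc2cc(OCc3ccccc3)ccc12
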